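A small charge of Q meets a large excess of X in the teal flask: if Z holds one X, the highest reading of Z, 27.7% of the Q charged, ties up that share of one equivalent out of 3 equiv.

| flask | Q | X | L | temperature | remark | time |
|---|---|---|---|---|---|---|
| teal | 0.10 M | 3 equiv | 0.20 equiv | −20 °C | the very flask that is asked about, followed so far |  |
| ochre | 0.10 M | 2 equiv | 0.20 equiv | −20 °C | run made earlier |  |
| flask | 0.10 M | 3.00 equiv | 0.200 equiv | −20 °C |  | 8.0 d |

| run | time / d | Z / % |
|---|---|---|
| teal | 0.500 | 27.7 |
| teal | 1.67 | 26.6 |
| teal | 3.00 | 23.3 |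
| teal | 4.00 | 22.0 |
| teal | 6.00 | 18.6 |
| teal | 8.00 | 16.2 |
| ochre | 0.208 | 14.5 |
| ochre | 0.333 | 18.5 |
| ochre | 0.500 | 20.0 |
| ochre | 0.833 | 20.8 |
| ochre | 1.67 | 18.9 |
| ochre | 2.50 | 16.7 |

(each reading ± 0.3 percentage points)

- zeta: at 8.0 d raise the temperature by 20 K, then wait 2.5 d
- beta: at 8.0 d take out 90% of the Z then present, then wait 2.5 d
- alpha: change nothing and wait 2.5 d more
- delta: at 8.0 d add X, 50.0% of the amount charged, then wait 2.5 d

- what is taken out of Z is counted as made
- what was read earlier has a scatter of 0.3 percentage points, one standard deviation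
- additions bring no volume worth counting
- the earlier runs do not show what temperature does; that part of a forecast is a guess

* Z, in percent of the Q first charged, at 8.0 d
* the option that brings most further Z ("none" if no option brings more than 2 percentage points) (zeta / beta / alpha / delta / none)
* Z present, with what was taken out counted in, in percent of the Q first charged, after alpha
* Z present, with what was taken out counted in, in percent of the Q first charged, after delta

So we freeze free X in teal, the pseudo-first-order condition. Z is up by 0.500 d and still falling at 8.00 d, so we take Z as a steady share of a pool, Q plus Z.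

How does that pool decay? In teal the fractional fall of Z is 0.0996 d⁻¹ in the first window of the decline and 0.0691 d⁻¹ in the last, a ratio of 0.694. Mean Z in those windows stands in the ratio 0.697. Within the scatter this is a hint of a second-order loss, for which 1/Z runs straight in time. We carry s, the slope of 1/Z against time with Z as a fraction of the Q charged, read in teal as 0.381 d⁻¹.

What does each option bring? From the last teal reading, 16.2%, s gives 14.0% after alpha. Teal over ochre at 1.67 d reads 1.41 for X raised 1.50 times, and delta raises charged X by that factor again, so we reckon 19.8% after delta. Beta, reckoned from that last reading, takes out 14.6%; with the pool's Z share taken as 27.7%, we reckon the count at 25.1%, more than delta. Both runs stand at −20 °C, so zeta stays unreckoned.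

The forecast gives 16.2%, then 13.4% after alpha, lower than our alpha, and 23.5% after delta, higher than our delta, and picks beta: “This holds under either decay explanation, so it is the narrow favourite.”

The teal flask gives 16.4% at 8.0 d, and beta is best at 8.2 percentage points, with 24.6% counted; alpha ends at 14.2% and delta at 19.1%.

Q + X ⇌ Z (K = 1.92 L mol⁻¹, k = 0.00411 L mol⁻¹ min⁻¹, Ea = 56.0 kJ mol⁻¹, ΔH = −42.0 kJ mol⁻¹); L + X ⇌ J (K = 25.0 L mol⁻¹, k = 0.0151 L mol⁻¹ min⁻¹, Ea = 63.0 kJ mol⁻¹, ΔH = −13.0 kJ mol⁻¹); 2 Q → D (k = 0.00106 L mol⁻¹ min⁻¹, Ea = 58.0 kJ mol⁻¹); (constants at −20 °C) In this flask Z over Q stands at 0.515 at 4.00 d and 0.522 at 8.00 d. From 16.4%, s gives 14.2% after alpha. Left until 80.0 d, s gives 2.98% of Z, and the teal flask holds 3.06%.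

Readings and results stem from a simulated flask from invented constants, and the scatter is random.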